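Ring A, the cyclohexene C1–C14–C13–C12=C11–C15 (verticillane numbering), is opened at C12–C13 and C1–C15. C12 and C15 are the α- and α′-carbons of a latent C11 ketone and stand 1,3 to each other, exactly as C13 and C1 do. The key step is therefore a one-pot [3+3] annulation: methyl 4-methyl-3-oxopentanoate is C-alkylated by the primary bromide (C13) of an enantiopure acyclic bromo mesylate that already carries the C2–C7 arm, and the derived dianion then displaces the C1 mesylate with inversion, creating quaternary C15 and the C1 stereocentre. Ring-closing metathesis and a transannular Claisen condensation later deliver the macrocycle and the cyclopentenedione.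

Key step: step 6

Numbering used below (bicyclo[9.3.1]pentadecane, verticillane type): C1 is the ring-A methine; C2–C10 form the nine-carbon bridge (C4 carries the exocyclic methylene C20, C6 the acetoxy group, C7=C8 is the E olefin with methyl C19, C9 is the doubly α methine, C10 a ketone); C11=C12 is the tetrasubstituted olefin; C13 and C14 are the ring-A methylenes; C15 is the gem-dimethyl carbon; C18 is the ketone carbon joining C12 to C9. Ring A is C1, C14, C13, C12, C11, C15; ring B is C9, C10, C11, C12, C18.

Assumption: (2R)-2-(2-bromoethyl)oxirane is taken as a purchasable building block; otherwise it would come from hydrolytic kinetic resolution of the commercial racemate.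

Step 1
Reactants: 1 acrolein (prop-2-enal); 2 3-chloro-2-(chloromethyl)prop-1-ene
Product: 3 rac-5-(chloromethyl)hexa-1,5-dien-3-ol
Conditions: Zn dust, sat. aq. NH4Cl/THF, 0 °C → rt (2 in threefold excess)
Reagents that add atoms: none
Why: Zinc-mediated Barbier allylation adds the 2-(chloromethyl)allyl unit 1,2 to the aldehyde (both allyl termini give the same product), the excess of 2 keeping the second allylic chloride intact; the carbinol is formed as a racemate.

Step 2
Reactants: 3 rac-5-(chloromethyl)hexa-1,5-dien-3-ol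
Product: 4 (3S)-5-(chloromethyl)hexa-1,5-dien-3-ol
Conditions: Ti(OiPr)4, D-(−)-diisopropyl tartrate, t-BuOOH (0.6 equiv), 4 Å MS, CH2Cl2, −20 °C
Reagents that add atoms: none
Why: Sharpless kinetic resolution of a secondary vinyl carbinol: with the D-tartrate the (R)-enantiomer should be epoxidised much faster, so the (S)-alcohol (future C6) is recovered enantio-enriched.

Step 3
Reactants: 4 (3S)-5-(chloromethyl)hexa-1,5-dien-3-ol
Product: 5 tert-butyl{[(3S)-5-(chloromethyl)hexa-1,5-dien-3-yl]oxy}dimethylsilane
Conditions: TBSCl, imidazole, DMF, 0 °C → rt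
Reagents that add atoms: tert-butyldimethylsilyl chloride, CC(C)(C)[Si](C)(C)Cl
Why: Standard silylation of a secondary alcohol; the base-stable silyl ether masks the C6 oxygen through the organometallic and enolate steps and prevents etherification onto the allylic chloride.

Step 4
Reactants: 5 tert-butyl{[(3S)-5-(chloromethyl)hexa-1,5-dien-3-yl]oxy}dimethylsilane; 6 (2R)-2-(2-bromoethyl)oxirane
Product: 8 (3S,8S)-1-bromo-8-{[tert-butyl(dimethyl)silyl]oxy}-6-methylidenedec-9-en-3-ol, via allylic Grignard reagent 7 (not isolated)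
Conditions: Mg turnings, THF, 0 °C (slow addition of 5); then 6, −30 → 0 °C; aq. NH4Cl
Reagents that add atoms: none
Why: Epoxide opening by an allylic Grignard reagent: the symmetric 2-substituted allyl unit attacks the epoxide CH2 (forming C2–C3) faster than the primary bromide, and the carbinol (future C1) keeps the configuration of 6.

Step 5
Reactants: 8 (3S,8S)-1-bromo-8-{[tert-butyl(dimethyl)silyl]oxy}-6-methylidenedec-9-en-3-ol
Product: 9 (3S,8S)-1-bromo-8-{[tert-butyl(dimethyl)silyl]oxy}-6-methylidenedec-9-en-3-yl methanesulfonate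
Conditions: MsCl, Et3N, CH2Cl2, 0 °C
Reagents that add atoms: methanesulfonyl chloride, CS(=O)(=O)Cl
Why: Sulfonylation of the secondary alcohol with retention; the primary bromide (C13) and the secondary mesylate (C1) are now the two electrophilic ends of the three-carbon unit C13–C14–C1.

Step 6
Reactants: 9 (3S,8S)-1-bromo-8-{[tert-butyl(dimethyl)silyl]oxy}-6-methylidenedec-9-en-3-yl methanesulfonate; 10 methyl 4-methyl-3-oxopentanoate
Product: 12 methyl (4S)-4-[(5S)-5-{[tert-butyl(dimethyl)silyl]oxy}-3-methylidenehept-6-en-1-yl]-3,3-dimethyl-2-oxocyclohexane-1-carboxylate, via alkylated keto ester 11 (not isolated)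
Conditions: 10 (1.1 equiv), NaH (1.05 equiv), THF–DMPU, 0 °C; 9, 0 → 40 °C; then LDA (2.3 equiv), −78 → 0 °C; aq. NH4Cl
Reagents that add atoms: none
Why: The sodium enolate of 10 is alkylated at its doubly activated carbon (C12) by the primary bromide of 9 (SN2; the secondary mesylate is far slower toward this stabilised nucleophile), and LDA then converts 11 into its dianion, whose α′-carbanion (the isopropyl carbon, C15) attacks the mesylate carbon C1 intramolecularly. The closest known reaction type is the α,α′-annulation of a β-keto ester with a 1,3-dielectrophile, the second stage being a β-keto ester dianion alkylation. Ring A closes in the 6-(enolendo)-exo-tet mode, the mode by which isopropyl ketone enolates are known to give 2,2-dimethylcyclohexanones. C1 is set by SN2 inversion at the enantiopure mesylate carbon, which traces back to epoxide 6; C15 is not stereogenic and the C12 centre is erased in step 7. The step needs C- over O-cyclisation and substitution over elimination: O-alkylation threatens only the monoanion, so the dianion is formed cold before warming, and attack by C12 itself would give a four-membered ring.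

Step 7
Reactants: 12 methyl (4S)-4-[(5S)-5-{[tert-butyl(dimethyl)silyl]oxy}-3-methylidenehept-6-en-1-yl]-3,3-dimethyl-2-oxocyclohexane-1-carboxylate
Product: 13 methyl (4R)-4-[(5S)-5-{[tert-butyl(dimethyl)silyl]oxy}-3-methylidenehept-6-en-1-yl]-3,3-dimethyl-2-{[(trifluoromethyl)sulfonyl]oxy}cyclohex-1-ene-1-carboxylate
Conditions: NaH, THF, 0 °C; PhNTf2, 0 °C → rt
Reagents that add atoms: N-phenylbis(trifluoromethanesulfonimide), O=S(=O)(N(c1ccccc1)S(=O)(=O)C(F)(F)F)C(F)(F)F
Why: Enol triflate formation by O-sulfonylation of the β-keto ester enolate, which can only form toward C12 because C15 is quaternary.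

Step 8
Reactants: 13 methyl (4R)-4-[(5S)-5-{[tert-butyl(dimethyl)silyl]oxy}-3-methylidenehept-6-en-1-yl]-3,3-dimethyl-2-{[(trifluoromethyl)sulfonyl]oxy}cyclohex-1-ene-1-carboxylate; 14 tributyl(2-methylprop-2-en-1-yl)stannane
Product: 15 methyl (4R)-4-[(5S)-5-{[tert-butyl(dimethyl)silyl]oxy}-3-methylidenehept-6-en-1-yl]-3,3-dimethyl-2-(3-methylbut-3-enoyl)cyclohex-1-ene-1-carboxylate
Conditions: Pd(PPh3)4 (5 mol%), LiCl, CO (3 atm), THF, 55 °C
Reagents that add atoms: carbon monoxide, [C-]#[O+]
Why: Carbonylative Stille coupling: oxidative addition to the enol triflate, CO insertion and transfer of the methallyl group from tin (its two termini are equivalent) install C10 as a ketone together with C9, C8 and C19.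

Step 9
Reactants: 15 methyl (4R)-4-[(5S)-5-{[tert-butyl(dimethyl)silyl]oxy}-3-methylidenehept-6-en-1-yl]-3,3-dimethyl-2-(3-methylbut-3-enoyl)cyclohex-1-ene-1-carboxylate
Product: 16 methyl (1R,6S,7E)-6-{[tert-butyl(dimethyl)silyl]oxy}-8,15,15-trimethyl-4-methylidene-10-oxobicyclo[9.3.1]pentadeca-7,11-diene-12-carboxylate
Conditions: second-generation Grubbs catalyst (H2IMes)(PCy3)Cl2Ru=CHPh (10 mol%), 1,4-benzoquinone (20 mol%), toluene (1 mM), 80 °C
Reagents that add atoms: none
Why: Ring-closing metathesis between the C7 vinyl group and the 1,1-disubstituted C8 olefin closes the twelve-membered ring while C9 is still a flexible CH2; the E trisubstituted olefin typical of this bridged ring family is expected to be favoured, and the C4 methylene and the C11=C12 olefin cannot form a viable ring.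

Step 10
Reactants: 16 methyl (1R,6S,7E)-6-{[tert-butyl(dimethyl)silyl]oxy}-8,15,15-trimethyl-4-methylidene-10-oxobicyclo[9.3.1]pentadeca-7,11-diene-12-carboxylate
Product: 17 6-O-(tert-butyldimethylsilyl)-6-O-deacetylcespitularin K
Conditions: KOtBu (2.2 equiv), THF, −20 → 0 °C; then AcOH
Reagents that add atoms: none
Why: Transannular Claisen (Dieckmann-type) condensation: the C9 enolate of the C10 ketone attacks the C18 ester in a 5-exo-trig acyl substitution to close ring B, and C9 is fixed by the bridge, which can only span the face of the enedione that carries the C1 arm.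

Step 11
Reactants: 17 6-O-(tert-butyldimethylsilyl)-6-O-deacetylcespitularin K
Product: 18 6-O-deacetylcespitularin K
Conditions: HF·pyridine, pyridine/THF, 0 °C → rt
Reagents that add atoms: none
Why: Desilylation of the allylic silyl ether under buffered, non-basic conditions that should leave the enedione and the acidic C9–H untouched.

Step 12
Reactants: 18 6-O-deacetylcespitularin K
Product: 19 cespitularin K
Conditions: Ac2O, pyridine, CH2Cl2, 0 °C → rt
Reagents that add atoms: acetic anhydride, CC(=O)OC(C)=O
Why: Acetylation of the secondary allylic alcohol with retention at C6; the bridge holds the C7=C8 olefin out of the plane of ring B, so tautomerisation to a 2-alkylidene dione is not expected.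

Compound list
1 | acrolein (prop-2-enal) | C=CC=O | starting material
2 | 3-chloro-2-(chloromethyl)prop-1-ene | C=C(CCl)CCl | starting material
3 | rac-5-(chloromethyl)hexa-1,5-dien-3-ol | C=CC(O)CC(=C)CCl | intermediate
4 | (3S)-5-(chloromethyl)hexa-1,5-dien-3-ol | C=C[C@@H](O)CC(=C)CCl | intermediate
5 | tert-butyl{[(3S)-5-(chloromethyl)hexa-1,5-dien-3-yl]oxy}dimethylsilane | C=C[C@@H](O[Si](C)(C)C(C)(C)C)CC(=C)CCl | intermediate
6 | (2R)-2-(2-bromoethyl)oxirane | BrCC[C@@H]1CO1 | starting material
7 | allylic Grignard reagent from 5, {2-[(2S)-2-{[tert-butyl(dimethyl)silyl]oxy}but-3-en-1-yl]prop-2-en-1-yl}magnesium chloride | C=C[C@@H](O[Si](C)(C)C(C)(C)C)CC(=C)C[Mg]Cl | intermediate (not isolated)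
8 | (3S,8S)-1-bromo-8-{[tert-butyl(dimethyl)silyl]oxy}-6-methylidenedec-9-en-3-ol | C=C[C@@H](O[Si](C)(C)C(C)(C)C)CC(=C)CC[C@H](O)CCBr | intermediate
9 | (3S,8S)-1-bromo-8-{[tert-butyl(dimethyl)silyl]oxy}-6-methylidenedec-9-en-3-yl methanesulfonate | C=C[C@@H](O[Si](C)(C)C(C)(C)C)CC(=C)CC[C@H](OS(C)(=O)=O)CCBr | intermediate
10 | methyl 4-methyl-3-oxopentanoate | COC(=O)CC(=O)C(C)C | starting material
11 | methyl 2-[(3R,8S)-8-{[tert-butyl(dimethyl)silyl]oxy}-3-(methanesulfonyloxy)-6-methylidenedec-9-en-1-yl]-4-methyl-3-oxopentanoate (same spatial arrangement at the mesylate carbon as in 9; epimers at C2) | COC(=O)C(CC[C@@H](OS(C)(=O)=O)CCC(=C)C[C@H](O[Si](C)(C)C(C)(C)C)C=C)C(=O)C(C)C | intermediate (not isolated)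
12 | methyl (4S)-4-[(5S)-5-{[tert-butyl(dimethyl)silyl]oxy}-3-methylidenehept-6-en-1-yl]-3,3-dimethyl-2-oxocyclohexane-1-carboxylate (epimers at C1, keto/enol) | COC(=O)C1CC[C@@H](CCC(=C)C[C@H](O[Si](C)(C)C(C)(C)C)C=C)C(C)(C)C1=O | intermediate
13 | methyl (4R)-4-[(5S)-5-{[tert-butyl(dimethyl)silyl]oxy}-3-methylidenehept-6-en-1-yl]-3,3-dimethyl-2-{[(trifluoromethyl)sulfonyl]oxy}cyclohex-1-ene-1-carboxylate | COC(=O)C1=C(OS(=O)(=O)C(F)(F)F)C(C)(C)[C@H](CCC(=C)C[C@H](O[Si](C)(C)C(C)(C)C)C=C)CC1 | intermediate
14 | tributyl(2-methylprop-2-en-1-yl)stannane | CCCC[Sn](CCCC)(CCCC)CC(C)=C | starting material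
15 | methyl (4R)-4-[(5S)-5-{[tert-butyl(dimethyl)silyl]oxy}-3-methylidenehept-6-en-1-yl]-3,3-dimethyl-2-(3-methylbut-3-enoyl)cyclohex-1-ene-1-carboxylate | COC(=O)C1=C(C(=O)CC(C)=C)C(C)(C)[C@H](CCC(=C)C[C@H](O[Si](C)(C)C(C)(C)C)C=C)CC1 | intermediate
16 | methyl (1R,6S,7E)-6-{[tert-butyl(dimethyl)silyl]oxy}-8,15,15-trimethyl-4-methylidene-10-oxobicyclo[9.3.1]pentadeca-7,11-diene-12-carboxylate | C=C1CC[C@@H]2CCC(C(=O)OC)=C(C(=O)C/C(C)=C/[C@@H](O[Si](C)(C)C(C)(C)C)C1)C2(C)C | intermediate
17 | 6-O-(tert-butyldimethylsilyl)-6-O-deacetylcespitularin K (tricyclic 2-alkenylcyclopent-4-ene-1,3-dione, silyl ether at C6) | C=C1CC[C@@H]2CCC3=C(C(=O)[C@H](C3=O)/C(C)=C/[C@@H](O[Si](C)(C)C(C)(C)C)C1)C2(C)C | intermediate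
18 | 6-O-deacetylcespitularin K (free C6 alcohol) | C=C1CC[C@@H]2CCC3=C(C(=O)[C@H](C3=O)/C(C)=C/[C@@H](O)C1)C2(C)C | intermediate
19 | cespitularin K | C=C1CC[C@@H]2CCC3=C(C(=O)[C@H](C3=O)/C(C)=C/[C@@H](OC(C)=O)C1)C2(C)C | target

Total step count: 12. Longest linear sequence: 12 steps (1 → 19).

Steps most likely to fail

Step 6. The hindered C15–C1 bond formation may be outrun by O-alkylation of the keto ester enolate (six-membered enol ether) or by elimination of the mesylate. The fallback splits the one-pot and changes the nucleophile to one that cannot O-cyclise. It sets out from 9 and 10: monoalkylation (NaH, THF–DMPU) is stopped at the alkylated keto ester 11, which is isolated and converted with TBSOTf/Et3N into its tert-butyldimethylsilyl enol ether F1. γ-Deprotonation of this β-silyloxy enoate at the isopropyl carbon with LDA (the way bis-silyl dienolates of acetoacetates are made) is followed by 6-exo-tet γ-alkylation by the mesylate, which should give the cyclic silyl enol ether F2 with the same inversion at C1. CsF/PhNTf2 then converts F2 directly into the enol triflate, so the route is rejoined at 13.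

Step 9. Ring closure may proceed with poor E/Z selectivity at the trisubstituted olefin or give way to dimerisation. The fallback sets out from 15 and no longer relies on the metathesis for geometry: the ring is closed at high dilution whatever the selectivity, and the (Z)-configured macrocyclic keto ester F4 (or the mixture) is then equilibrated by reversible thiyl-radical addition (PhSSPh cat., hν, benzene). This sets the olefin under thermodynamic control toward the E isomer and rejoins the route at 16.

Step 8. Direct (non-carbonylative) allyl transfer or migration of the β,γ-double bond into conjugation may compete with acyl transfer. The fallback sets out from 13: Sonogashira coupling with commercial 2-methylbut-1-en-3-yne (PdCl2(PPh3)2, CuI, Et3N) gives the dienyne ester F3. Its alkyne is then hydrated with participation of the neighbouring ester carbonyl (Ph3PAuCl/AgOTf, aqueous dioxane; 5-exo-dig attack places the oxygen on the ring-side carbon C10), which returns the β,γ-unsaturated ketone and rejoins the route at 15.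

Further compounds
F1 | step 6 | methyl 2-[(3S,8S)-8-{[tert-butyl(dimethyl)silyl]oxy}-3-(methanesulfonyloxy)-6-methylidenedec-9-en-1-yl]-3-{[tert-butyl(dimethyl)silyl]oxy}-4-methylpent-2-enoate | COC(=O)C(CC[C@@H](OS(C)(=O)=O)CCC(=C)C[C@H](O[Si](C)(C)C(C)(C)C)C=C)=C(O[Si](C)(C)C(C)(C)C)C(C)C
F2 | step 6 | methyl (4R)-4-[(5S)-5-{[tert-butyl(dimethyl)silyl]oxy}-3-methylidenehept-6-en-1-yl]-2-{[tert-butyl(dimethyl)silyl]oxy}-3,3-dimethylcyclohex-1-ene-1-carboxylate | COC(=O)C1=C(O[Si](C)(C)C(C)(C)C)C(C)(C)[C@H](CCC(=C)C[C@H](O[Si](C)(C)C(C)(C)C)C=C)CC1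
F3 | step 8 | methyl (4R)-4-[(5S)-5-{[tert-butyl(dimethyl)silyl]oxy}-3-methylidenehept-6-en-1-yl]-3,3-dimethyl-2-(3-methylbut-3-en-1-yn-1-yl)cyclohex-1-ene-1-carboxylate | COC(=O)C1=C(C#CC(C)=C)C(C)(C)[C@H](CCC(=C)C[C@H](O[Si](C)(C)C(C)(C)C)C=C)CC1
F4 | step 9 | methyl (1R,6S,7Z)-6-{[tert-butyl(dimethyl)silyl]oxy}-8,15,15-trimethyl-4-methylidene-10-oxobicyclo[9.3.1]pentadeca-7,11-diene-12-carboxylate | C=C1CC[C@@H]2CCC(C(=O)OC)=C(C(=O)C/C(C)=C\[C@@H](O[Si](C)(C)C(C)(C)C)C1)C2(C)C
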